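## The problem

Compound 18 is a flavone whose ring A carries a methoxy group at C5, a free hydroxyl at C7 and, at C8, a piperidine joined through C2' by a single aryl–alkyl bond. Its only stereocentre is C2' (R). Nothing else in the molecule can relay stereochemistry to it, so it must come from a reagent or an auxiliary. C2' is benzylic to a phloroglucinol-type ring and bears a basic nitrogen next to a phenol, so 18 is a phenolic Mannich base. Heat, base acting on the phenolate/ammonium zwitterion, or strong acid can break C2'–N to an ortho-quinone methide, and reclosure scrambles C2'. Attaching the amine ring to a preformed flavone would give C6/C8 mixtures. The free secondary amine also intercepts any acylating agent used to build ring C, and hydroxide opens the chromone at C2. The feature that helps is this: without C2, C3, C4 and the phenyl group, ring A is a 2-substituted 5-methoxyresorcinol with C8 and C5 on a local twofold axis. Rotation about C8–C2' exchanges the two hydroxyls (future O1 and O7) and the two ring CH carbons (future C4a and C6), so an annulation forming C4a–C4 and O1–C2 can only give the 8-piperidinyl isomer.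

## Retrosynthesis

**18 ⇒ 17 (N–acyl bond).** The last operation should be mild and leave C2' alone, so the nitrogen is carried as a trifluoroacetamide. This group survives a hot, acid-free annulation, cannot close onto the neighbouring phenol as a carbamate would, and is removed by carbonate at room temperature.

**17 ⇒ 13 + 14 (C4a–C4 and O1–C2).** Cutting both bonds of ring C removes nine carbons at once and leaves the symmetric resorcinol 13 and commercial ethyl benzoylacetate 14. The neighbouring cut at C8–C2' (aminoalkylation of a preformed flavone) would be racemic and unselective between C6 and C8. A stepwise route through an acetophenone and a 1,3-diketone would cost several steps in strong base. The forward reaction must give C-acylation and chromone (not coumarin) closure, and must keep C2'–N intact; it passes through benzoylketene 15 and diketone 16.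

**13 ⇒ 11 (N–acyl bond).** The amide is made from the amine hydrochloride 11 by over-acylation to 12 and selective methanolysis of the two aryl esters. No selectivity between N and O is needed in the acylation itself.

**11 ⇒ 10 (S–N and two O–CH2 bonds).** The sulfinyl auxiliary and both methoxymethyl ethers are acid-labile, so one treatment with methanolic HCl should release all three and deliver the stable ammonium salt.

**10 ⇒ 9 (N1'–C6').** The piperidine is closed by N-alkylation at the remote primary carbon. The other ring bond to nitrogen, C2'–N, is not a sensible cut, because a leaving group on this very electron-rich benzylic carbon would ionise and racemise.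

**9 ⇒ 6 + 7 (C2'–C3', sets C2').** Adding the four-carbon chain, as Grignard reagent 8 made from 7, to the sulfinyl aldimine 6 forms the stereocentre irreversibly under auxiliary control. Catalytic reduction of a cyclic imine would be shorter on paper, but is poorly charted for a di-ortho-substituted aryl group. Here the two possible products are diastereomers, so the purity of 9 can be raised by chromatography or crystallisation whatever the selectivity.

**6 ⇒ 4 + 5 (C=N).** Condensation of aldehyde 4 with commercial (S)-tert-butanesulfinamide 5.

**4 ⇒ 2 ⇒ 1 (aryl–CHO, then O–CH2).** The formyl group enters by lithiation of 2 (via aryllithium 3) between its two methoxymethyl ethers. This is the same symmetric position that later becomes C8, so the directing groups do the regiochemical work. Ether 2 comes from commercial 5-methoxyresorcinol 1.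

## Roads not taken

**Alternative 1:** The piperidine is cut at C2'–C3' and N1'–C6'. Forward, a chiral phosphoric acid would catalyse addition of the silyloxydiene A2 to the N-(4-methoxyphenyl) aldimine A1 (from aldehyde 4), and ring closure with loss of methanol would give dihydropyridone A3. Its merit is catalytic enantiocontrol without an auxiliary, and on that count it is better than the chosen plan. Its weak points are specific to this target. A1 is di-ortho-substituted, its aryl ring is twisted out of conjugation, and its acetal oxygens compete for the catalyst. A3 carries a C4' carbonyl and a C5'=C6' double bond that must both be removed. The N-aryl group is normally removed oxidatively, for example with (NH4)2Ce(NO3)6, which ring A would not tolerate. At least four extra steps follow the key step, and ring C is still to be made. The chosen plan pays with a stoichiometric auxiliary, but the piperidine arrives at the right oxidation level and the auxiliary leaves in the same acid step that frees the phenols.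

**Alternative 2:** The cut is N1'–C2'. Forward, a chiral phosphoric acid would protonate the ortho-hydroxystyrene A4 at C3' to an ortho-quinone methide, and the carbamate nitrogen would add to C2' to give A5. This is the shortest route to a free-phenol, N-acylated piperidinylresorcinol, and A5 is one protecting-group exchange from 13. If it worked with high selectivity it would beat the chosen plan in step count and atom economy. The weak point is that the ionisation that forms C2'–N can also undo it under the same acid, so the enantiomeric purity can erode with time. The ring carbons of A4 are strong competing nucleophiles, and the electron-rich styrene is prone to oligomerise. The chosen plan sets against this a stereocentre formed irreversibly, by an addition with a well-tested model and separable diastereomers.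

**Alternative 3:** The cut is C5'–C6' and N1'–C6', with carbon monoxide as C6'. Forward, Rh(acac)(CO)2 with BIPHEPHOS under CO and H2 would hydroformylate the terminal alkene of homoallylic carbamate A6, and condensation of nitrogen with the aldehyde would give enecarbamate A7. The merits are atom economy and a reliable allyl transfer to make A6; that allyl transfer is probably less sensitive to the ortho ethers than the 4-chlorobutyl Grignard addition. However, A6 would take its stereocentre from the same sulfinyl aldimine 6, so nothing is gained in stereocontrol. The route also needs an exchange of sulfinyl for Boc, pressure equipment and a hydrogenation of A7, about three more steps than the direct N-alkylation. The chosen plan brings in all four carbons at once and closes the ring by a simple substitution.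

Key step: step 8

Remark on the chemistry: the configuration at C2' in step 4 is assigned from the closed, magnesium-bridged chair model for Grignard additions to tert-butanesulfinyl aldimines in CH2Cl2; amine 11 is handled as its hydrochloride and 18 as the free base.

## Route

Step 1
Reactants: 1 5-methoxyresorcinol
Product: 2 1-methoxy-3,5-bis(methoxymethoxy)benzene
Conditions: NaH, MOMCl, DMF, 0 °C → rt
Reagents that add atoms: chloromethyl methyl ether, COCCl
Why: Williamson etherification of both phenoxides with the reactive α-chloro ether; the methoxymethyl ethers are the directing groups for step 2 and are acid-labile like the later sulfinyl group.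

Step 2
Reactants: 2 1-methoxy-3,5-bis(methoxymethoxy)benzene
Product: 4 4-methoxy-2,6-bis(methoxymethoxy)benzaldehyde, via aryllithium 3 (not isolated)
Conditions: n-BuLi, TMEDA, THF, 0 °C; DMF, 0 °C → rt; H2O
Reagents that add atoms: N,N-dimethylformamide, CN(C)C=O
Why: Directed ortho-metalation; the position flanked by two chelating methoxymethyl ethers should be lithiated in preference to those flanked by one such ether and the methoxy group, and aryllithium 3 is formylated by DMF (Bouveault-type formylation).

Step 3
Reactants: 4 4-methoxy-2,6-bis(methoxymethoxy)benzaldehyde; 5 (S)-2-methylpropane-2-sulfinamide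
Product: 6 (S,E)-N-[[4-methoxy-2,6-bis(methoxymethoxy)phenyl]methylidene]-2-methylpropane-2-sulfinamide
Conditions: Ti(OEt)4, THF, rt → 50 °C
Reagents that add atoms: none
Why: Condensation of an aldehyde with tert-butanesulfinamide, with Ti(OEt)4 as Lewis acid and water scavenger; it should give the E-aldimine without touching the sulfur stereocentre.

Step 4
Reactants: 6 (S,E)-N-[[4-methoxy-2,6-bis(methoxymethoxy)phenyl]methylidene]-2-methylpropane-2-sulfinamide; 7 1-bromo-4-chlorobutane
Product: 9 (S)-N-[(R)-5-chloro-1-[4-methoxy-2,6-bis(methoxymethoxy)phenyl]pentyl]-2-methylpropane-2-sulfinamide, via Grignard reagent 8 (not isolated)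
Conditions: 7, Mg, Et2O, 30 °C; then 6, CH2Cl2, −48 °C → rt; H2O
Reagents that add atoms: none
Why: Magnesium inserts into the C–Br bond and leaves C–Cl alone, and the Grignard reagent adds 1,2 to the sulfinyl aldimine. In CH2Cl2 the addition should run through a six-membered chair with magnesium on the sulfinyl oxygen and tert-butyl equatorial, which delivers the chain to the Re face of the (S)-configured E-aldimine and sets C2' as R. The minor diastereomer should be removable by chromatography.

Step 5
Reactants: 9 (S)-N-[(R)-5-chloro-1-[4-methoxy-2,6-bis(methoxymethoxy)phenyl]pentyl]-2-methylpropane-2-sulfinamide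
Product: 10 (R)-1-[(S)-tert-butylsulfinyl]-2-[4-methoxy-2,6-bis(methoxymethoxy)phenyl]piperidine
Conditions: NaH, DMF, 0 °C → rt
Reagents that add atoms: none
Why: Intramolecular N-alkylation of the sodium sulfinamide at the primary chloride (6-exo-tet substitution) closes the piperidine; C2' is not involved.

Step 6
Reactants: 10 (R)-1-[(S)-tert-butylsulfinyl]-2-[4-methoxy-2,6-bis(methoxymethoxy)phenyl]piperidine
Product: 11 (R)-5-methoxy-2-(piperidin-2-yl)benzene-1,3-diol hydrochloride
Conditions: HCl (3 M in MeOH), rt; evaporate, triturate with Et2O
Reagents that add atoms: hydrogen chloride, Cl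
Why: Acid methanolysis cleaves the S–N bond within minutes and transacetalises both methoxymethyl ethers more slowly; the amine is protonated throughout and is isolated as the air-stable salt.

Step 7
Reactants: 11 (R)-5-methoxy-2-(piperidin-2-yl)benzene-1,3-diol hydrochloride
Product: 13 (R)-1-[2-(2,6-dihydroxy-4-methoxyphenyl)piperidin-1-yl]-2,2,2-trifluoroethanone, via tris(trifluoroacetyl) intermediate 12 (not isolated)
Conditions: TFAA, Et3N, CH2Cl2, 0 °C; then MeOH, 0 °C → rt
Reagents that add atoms: trifluoroacetic anhydride, O=C(OC(=O)C(F)(F)F)C(F)(F)F
Why: Exhaustive trifluoroacetylation of nitrogen and both phenols, then chemoselective methanolysis of the two very labile aryl trifluoroacetates, should leave only the amide; this makes nitrogen non-basic and non-nucleophilic for step 8.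

Step 8
Reactants: 13 (R)-1-[2-(2,6-dihydroxy-4-methoxyphenyl)piperidin-1-yl]-2,2,2-trifluoroethanone; 14 ethyl benzoylacetate
Product: 17 (R)-7-hydroxy-5-methoxy-2-phenyl-8-[1-(trifluoroacetyl)piperidin-2-yl]-4H-chromen-4-one, via benzoylketene 15 (not isolated), via diketone 16 (not isolated)
Conditions: 14 (2 equiv), Ph2O, 240 °C (microwave), N2 sweep, short heating
Reagents that add atoms: none
Why: On heating, 14 loses ethanol to give benzoylketene 15, which acylates one of the two equivalent ring carbons of 13 that lie ortho to a hydroxyl and ortho to the methoxy group, directly or by O-acylation and acyl shift, to give the ortho-hydroxyaryl 1,3-diketone 16 (bond C4a–C4). The neighbouring phenol oxygen then adds to the benzoyl carbonyl in a 6-exo-trig closure and the hemiketal loses water, which forms O1–C2 and ring C. The closest known reaction is the Mentzer pyrone synthesis (thermal Simonis-type condensation), in which phloroglucinol and ethyl benzoylacetate give 5,7-dihydroxyflavone without a catalyst. No stereocentre is formed and C2' is a spectator. Chromone rather than 4-phenylcoumarin is needed: with no acid present the ring carbon attacks the acyl carbon of the ketene and not the ketone carbonyl, as the Pechmann mode would require, and the trioxygenated ring is nucleophilic enough for uncatalysed C-acylation. Regiochemistry needs no control, because rotation about the C8–C2' bond exchanges the two hydroxyls and the two free ring positions, so every annulation mode gives the 8-substituted 7-hydroxy-5-methoxyflavone. Retention at C2' rests on the trifluoroacetamide, whose nitrogen is neither basic nor a good leaving group without acid, and on the short heating time; a 7-O-benzoylacetyl ester, should it form, is cleaved in step 9.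

Step 9
Reactants: 17 (R)-7-hydroxy-5-methoxy-2-phenyl-8-[1-(trifluoroacetyl)piperidin-2-yl]-4H-chromen-4-one
Product: 18 (R)-7-hydroxy-5-methoxy-2-phenyl-8-(piperidin-2-yl)-4H-chromen-4-one
Conditions: K2CO3, MeOH/H2O, 0 °C → rt; neutralise to pH 7–8 and isolate cold
Reagents that add atoms: none
Why: Base solvolysis of the activated trifluoroacetamide; the chromone, a vinylogous ester, and the aryl methyl ether should not react at room temperature, and keeping the mixture cold avoids ring opening at C2'–N in the zwitterionic product.

## Compound list

1 | 5-methoxyresorcinol (5-methoxybenzene-1,3-diol) | COc1cc(O)cc(O)c1 | starting material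
2 | 1-methoxy-3,5-bis(methoxymethoxy)benzene | COCOc1cc(OC)cc(OCOC)c1 | intermediate
3 | [4-methoxy-2,6-bis(methoxymethoxy)phenyl]lithium | [Li]c1c(OCOC)cc(OC)cc1OCOC | intermediate
4 | 4-methoxy-2,6-bis(methoxymethoxy)benzaldehyde | COCOc1cc(OC)cc(OCOC)c1C=O | intermediate
5 | (S)-2-methylpropane-2-sulfinamide | CC(C)(C)[S@](=O)N | starting material
6 | (S,E)-N-[[4-methoxy-2,6-bis(methoxymethoxy)phenyl]methylidene]-2-methylpropane-2-sulfinamide | CC(C)(C)[S@](=O)/N=C/c1c(OCOC)cc(OC)cc1OCOC | intermediate
7 | 1-bromo-4-chlorobutane | ClCCCCBr | starting material
8 | (4-chlorobutyl)magnesium bromide | ClCCCC[Mg]Br | intermediate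
9 | (S)-N-[(R)-5-chloro-1-[4-methoxy-2,6-bis(methoxymethoxy)phenyl]pentyl]-2-methylpropane-2-sulfinamide | CC(C)(C)[S@](=O)N[C@H](CCCCCl)c1c(OCOC)cc(OC)cc1OCOC | intermediate
10 | (R)-1-[(S)-tert-butylsulfinyl]-2-[4-methoxy-2,6-bis(methoxymethoxy)phenyl]piperidine | CC(C)(C)[S@](=O)N1CCCC[C@@H]1c1c(OCOC)cc(OC)cc1OCOC | intermediate
11 | (R)-5-methoxy-2-(piperidin-2-yl)benzene-1,3-diol hydrochloride | COc1cc(O)c([C@H]2CCCCN2)c(O)c1.Cl | intermediate
12 | (R)-5-methoxy-2-[1-(trifluoroacetyl)piperidin-2-yl]-1,3-phenylene bis(trifluoroacetate) | COc1cc(OC(=O)C(F)(F)F)c([C@H]2CCCCN2C(=O)C(F)(F)F)c(OC(=O)C(F)(F)F)c1 | intermediate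
13 | (R)-1-[2-(2,6-dihydroxy-4-methoxyphenyl)piperidin-1-yl]-2,2,2-trifluoroethanone | COc1cc(O)c([C@H]2CCCCN2C(=O)C(F)(F)F)c(O)c1 | intermediate
14 | ethyl benzoylacetate (ethyl 3-oxo-3-phenylpropanoate) | CCOC(=O)CC(=O)c1ccccc1 | starting material
15 | benzoylketene (3-oxo-3-phenylprop-1-en-1-one) | O=C=CC(=O)c1ccccc1 | intermediate
16 | 1-[2,4-dihydroxy-6-methoxy-3-[(R)-1-(trifluoroacetyl)piperidin-2-yl]phenyl]-3-phenylpropane-1,3-dione | COc1cc(O)c([C@H]2CCCCN2C(=O)C(F)(F)F)c(O)c1C(=O)CC(=O)c1ccccc1 | intermediate
17 | (R)-7-hydroxy-5-methoxy-2-phenyl-8-[1-(trifluoroacetyl)piperidin-2-yl]-4H-chromen-4-one | COc1cc(O)c([C@H]2CCCCN2C(=O)C(F)(F)F)c2oc(-c3ccccc3)cc(=O)c12 | intermediate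
18 | (R)-7-hydroxy-5-methoxy-2-phenyl-8-(piperidin-2-yl)-4H-chromen-4-one | COc1cc(O)c([C@H]2CCCCN2)c2oc(-c3ccccc3)cc(=O)c12 | target

## Step count and risks

Total step count: 9. Longest linear sequence: 9 steps (1 to 18); compounds 5, 7 and 14 enter as purchased materials.

**Key step (step 8).** The most likely failure is loss of configuration: at 240 °C the benzylic C2'–N bond may open reversibly to an ortho-quinone methide. Other risks are O-acylation without acyl shift, closure in the coumarin sense, self-condensation of 14, and transfer of the trifluoroacetyl group from N to O followed by N-acylation by 15. The fallback sets out from 13 and returns at 17, and runs at or below 60 °C without acid. One equivalent of N-iodosuccinimide in MeCN at −20 °C should iodinate one of the two equivalent ring positions to give (R)-1-[2-(2,6-dihydroxy-3-iodo-4-methoxyphenyl)piperidin-1-yl]-2,2,2-trifluoroethanone F1. Carbonylative Sonogashira coupling of F1 with phenylacetylene (CO balloon, PdCl2(PPh3)2, Et2NH) would give 1-[2,4-dihydroxy-6-methoxy-3-[(R)-1-(trifluoroacetyl)piperidin-2-yl]phenyl]-3-phenylprop-2-yn-1-one F2. In the amine medium F2 closes by 6-endo-dig oxa-Michael addition to 17. The symmetry argument holds for the iodination as it does for the annulation.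

**Grignard addition (step 4).** The ortho acetal oxygens may hold magnesium and open a non-chair pathway, giving poor or even inverted facial selectivity. The di-ortho-substituted aldimine may also react slowly, and reagent 8 may be consumed by coupling. The fallback sets out from 6 and returns at 10. Allyl bromide and In powder in saturated aqueous NaBr, where the ethers cannot compete for the metal, should give (S)-N-[(R)-1-[4-methoxy-2,6-bis(methoxymethoxy)phenyl]but-3-en-1-yl]-2-methylpropane-2-sulfinamide F3 by the same closed model. N-allylation (NaH, allyl bromide, DMF) gives (S)-N-allyl-N-[(R)-1-[4-methoxy-2,6-bis(methoxymethoxy)phenyl]but-3-en-1-yl]-2-methylpropane-2-sulfinamide F4. Ring-closing metathesis with the second-generation Grubbs catalyst gives (R)-1-[(S)-tert-butylsulfinyl]-2-[4-methoxy-2,6-bis(methoxymethoxy)phenyl]-1,2,3,6-tetrahydropyridine F5, and hydrogenation (H2, Pd/C, EtOAc) gives 10. If the sense of induction proves opposite, the enantiomer of 5 is used.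

**Acid deprotection (step 6).** Hours in protic acid may ionise the benzylic C2'–N+ bond (solvolysis and loss of configuration), and the formaldehyde acetal set free may alkylate the very nucleophilic ring. The fallback sets out from 10 and returns at 13, changing the order of events. Brief treatment with two equivalents of HCl (dioxane/MeOH, 0 °C) should cleave only the S–N bond and give (R)-2-[4-methoxy-2,6-bis(methoxymethoxy)phenyl]piperidine F6. TFAA and Et3N convert F6 into (R)-2,2,2-trifluoro-1-[2-[4-methoxy-2,6-bis(methoxymethoxy)phenyl]piperidin-1-yl]ethanone F7. The acetals of F7 are then removed without protic acid by Me3SiOTf and 2,2'-bipyridyl in CH2Cl2 at 0 °C followed by water, which gives 13.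

**Final deprotection (step 9).** Solvolysis of the hindered tertiary trifluoroacetamide may be slow. Forcing it with heat invites retro-Mannich opening of the phenolate/ammonium zwitterion (loss of configuration) and hydroxide attack at C2 of the chromone. The fallback sets out from 17 and returns at 18 by reductive cleavage with NaBH4 in EtOH at 0 °C to rt. Hydride adds to the activated trifluoroacetyl carbonyl and the hemiaminal collapses to the amine. The chromone carbonyl, deactivated further by the 7-phenoxide, should be slow to react. This fallback makes no new compound (F0).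

## Further compounds

F1 | step 8 | (R)-1-[2-(2,6-dihydroxy-3-iodo-4-methoxyphenyl)piperidin-1-yl]-2,2,2-trifluoroethanone | COc1cc(O)c([C@H]2CCCCN2C(=O)C(F)(F)F)c(O)c1I
F2 | step 8 | 1-[2,4-dihydroxy-6-methoxy-3-[(R)-1-(trifluoroacetyl)piperidin-2-yl]phenyl]-3-phenylprop-2-yn-1-one | COc1cc(O)c([C@H]2CCCCN2C(=O)C(F)(F)F)c(O)c1C(=O)C#Cc1ccccc1
F3 | step 4 | (S)-N-[(R)-1-[4-methoxy-2,6-bis(methoxymethoxy)phenyl]but-3-en-1-yl]-2-methylpropane-2-sulfinamide | CC(C)(C)[S@](=O)N[C@H](CC=C)c1c(OCOC)cc(OC)cc1OCOC
F4 | step 4 | (S)-N-allyl-N-[(R)-1-[4-methoxy-2,6-bis(methoxymethoxy)phenyl]but-3-en-1-yl]-2-methylpropane-2-sulfinamide | CC(C)(C)[S@](=O)N(CC=C)[C@H](CC=C)c1c(OCOC)cc(OC)cc1OCOC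
F5 | step 4 | (R)-1-[(S)-tert-butylsulfinyl]-2-[4-methoxy-2,6-bis(methoxymethoxy)phenyl]-1,2,3,6-tetrahydropyridine | CC(C)(C)[S@](=O)N1CC=CC[C@@H]1c1c(OCOC)cc(OC)cc1OCOC
F6 | step 6 | (R)-2-[4-methoxy-2,6-bis(methoxymethoxy)phenyl]piperidine | COCOc1cc(OC)cc(OCOC)c1[C@H]1CCCCN1
F7 | step 6 | (R)-2,2,2-trifluoro-1-[2-[4-methoxy-2,6-bis(methoxymethoxy)phenyl]piperidin-1-yl]ethanone | COCOc1cc(OC)cc(OCOC)c1[C@H]1CCCCN1C(=O)C(F)(F)F
F0 | step 9 | none | none
A1 | alternative 1 | (E)-N-(4-methoxyphenyl)-1-[4-methoxy-2,6-bis(methoxymethoxy)phenyl]methanimine | COCOc1cc(OC)cc(OCOC)c1/C=N/c1ccc(OC)cc1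
A2 | alternative 1 | (E)-1-methoxy-3-(trimethylsilyloxy)buta-1,3-diene | CO/C=C/C(=C)O[Si](C)(C)C
A3 | alternative 1 | (R)-2-[4-methoxy-2,6-bis(methoxymethoxy)phenyl]-1-(4-methoxyphenyl)-2,3-dihydropyridin-4(1H)-one | COCOc1cc(OC)cc(OCOC)c1[C@H]1CC(=O)C=CN1c1ccc(OC)cc1
A4 | alternative 2 | tert-butyl N-[(E)-5-(2,6-dihydroxy-4-methoxyphenyl)pent-4-en-1-yl]carbamate | COc1cc(O)c(/C=C/CCCNC(=O)OC(C)(C)C)c(O)c1
A5 | alternative 2 | tert-butyl (R)-2-(2,6-dihydroxy-4-methoxyphenyl)piperidine-1-carboxylate | COc1cc(O)c([C@H]2CCCCN2C(=O)OC(C)(C)C)c(O)c1
A6 | alternative 3 | tert-butyl N-[(R)-1-[4-methoxy-2,6-bis(methoxymethoxy)phenyl]but-3-en-1-yl]carbamate | COCOc1cc(OC)cc(OCOC)c1[C@@H](CC=C)NC(=O)OC(C)(C)C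
A7 | alternative 3 | tert-butyl (R)-2-[4-methoxy-2,6-bis(methoxymethoxy)phenyl]-3,4-dihydro-2H-pyridine-1-carboxylate | COCOc1cc(OC)cc(OCOC)c1[C@H]1CCC=CN1C(=O)OC(C)(C)C
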